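The easy entry comes first: the first step has no catalyst on its left-hand side, so the starting material leaves at 0.73 h⁻¹ whatever the catalyst charge.

| flask | starting material | catalyst | time |
|---|---|---|---|
| zeta | 0.80 M | 6.0 mM | 2.0 h |
| alpha | 0.80 M | 20 mM | 2.0 h |
| gamma | 0.80 M | 60 mM | 2.0 h |
| theta | 0.80 M | 200 mM | 2.0 h |
| delta | 0.80 M | 500 mM | 2.0 h |

    starting material → intermediate (k1 = 0.73 h⁻¹)
    catalyst + intermediate → catalyst + target (k2 = 41 L mol⁻¹ h⁻¹)
    catalyst + target → catalyst + over-reaction product (k3 = 11 L mol⁻¹ h⁻¹)

- "hardly changes" means that all values lie within two and a half points (for a concentration: within two and a half percent of the largest)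
- run time (zeta): 2.0 h

- amount of target at the end, in percent of the starting material charged for zeta, alpha, gamma, theta, delta, in this order
- the shape of the row from first to last (rises, then falls / rises all the way / hardly changes / falls, then rises / falls all the way)

The catalyst stands on both sides of the other two steps, so [catalyst] stays at its charge and each of these steps is pseudo-first-order. I book theta first. There, intermediate turns into target with the constant 8.20 h⁻¹, which I call the fill, and target is lost with 2.20 h⁻¹, the drain. Both are faster than the first step, so after the start-up, intermediate and target follow the starting material down at its own pace.

Setting making minus loss equal to that fall gives [intermediate]/[starting material] = first-step constant/(fill − first-step constant), and [target]/[intermediate] = fill/(drain − first-step constant). The product, 0.545 in theta, is what I carry: the tail ratio, the [target] held per [starting material] once the start-up has died away.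

The ledger for theta at 2.0 h, with the over-reaction product found by difference:

| Entry | Share of the charge |
|---|---|
| Starting material left | 23.2% |
| Intermediate | 2.27% |
| Target | 12.7% |
| Over-reaction product | 61.8% |

Target starts from zero, and the start-up term still stands at 1.23% of its first size, so I expect my target entry to be high and my over-reaction entry low.

The tail ratio does not serve zeta, whose drain of 0.0660 h⁻¹ is slower than the first step. In zeta, the half-life of intermediate by the second step, 2.8 h, is longer than the run, so slow filling holds the target down. I commit to a row that rises, then falls, as a judgement, since I have reckoned neither alpha nor gamma.

The forecast gives 18.6%, 38.1%, 36.8%, 11.8% and 3.7%, with the shape rises, then falls. At high catalyst it says the target is “over-reacted and sits at a small quasi-steady level”. Its theta value lies below my 12.7%.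

The simulation gives 18.6%, 38.1%, 36.8%, 11.8% and 3.69%, and the shape rises, then falls, as the forecast said. In theta, the over-reaction product stands at 62.7% beside 11.8% of target. The tail ratio carries to delta, where the fill is 20.5 h⁻¹ and the drain 5.50 h⁻¹. This gives a ratio of 0.159, and with 23.2% of starting material left, 3.69% of target; delta holds 3.69%.

Its constants stand for no real mixture.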